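## Structural features

The target 15 is an achiral, symmetric dibenzyl ether: two identical benzene rings joined through a C7H2–O–C7'H2 bridge. Each ring is pentasubstituted in one unbroken sequence: C1 carries the benzylic CH2, C2 and C3 carry bromine, C4 and C5 carry hydroxyl, and only C6 carries hydrogen. There is no stereocentre, so no stereocentres stand next to each other and nothing has to be set or preserved. The fragile elements are:
- the two catechols, which oxidise to o-quinones, most readily as their anions;
- the central ether, which is a 4-hydroxybenzyl ether (C4–OH is para to C1) and can ionise to a quinone methide under acid or heat and then exchange with an alcohol solvent;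
- the four C–Br bonds, which rule out hydrogenolysis, dissolving metals and most organometallic steps late in the route.

The real difficulty is regiochemical. Two adjacent bromines must sit at C2 and C3, whereas electrophilic substitution of a 4-substituted catechol is drawn equally to C6 and releases acid that endangers the ether. The key step exploits the fact that in each ring the run C1=C2(Br)–C3(Br)=C4(O) is the diene C6=C5–C4=C3 of a 2-pyranone that already bears all four substituents, while C5(O)–C6(H) is a ketene acetal. The lactone bridge leaves as CO2. Because the two halves are identical, every operation is either done on a monomer or done twice on one molecule.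

## Logic of the disconnections

15 ⇒ 14. The four O–protecting-group bonds are cut (O–acyl at C4, O–Si at C5, in both rings). The free catechols and the 4-hydroxybenzyl ether are the most sensitive features, so they are exposed only in the last operation. The gain is that the final step is a single mild solvolysis. The demand is a cold, oxygen-free, basic cleavage that leaves the CH2–O–CH2 bridge and the C–Br bonds alone.

14 ⇒ 9 + 11. In each ring C6–C1 and C4–C5 are cut (four skeletal bonds in all) and the lactone bridge O–C(=O) is restored between C1 and C4. This is the place to cut because the diene half then carries all of the benzylic carbon, both bromines and the C4 oxygen, and the two-carbon partner brings the C5 oxygen and C6–H. Both arene rings are reduced to pyranones, and no aromatic substitution is needed afterwards. The forward step must be a regioselective inverse-electron-demand cycloaddition, followed by decarboxylative cycloreversion and loss of silanol, and all of this must happen twice.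

11 ⇒ 10. One O–Si bond is cut, which is enolisation and O-silylation in the forward sense. The demand is O- over C-silylation.

9 ⇒ 7 + 8. One C7–O bond of the bridge is cut. The symmetry makes both partners derivatives of one monomer. A silver-oxide etherification joins an alcohol with a halide, not two alcohols, so one half must be the bromide. The forward step must be neutral enough for an enol ester and an enol lactone.

8 ⇒ 7. The C–Br bond at the exocyclic carbon is exchanged for C–OH. The demand is neutral activation of a primary alcohol.

7 ⇒ 5 + 6. The O–acyl bond at the C3 oxygen is cut. A hindered acyl group is chosen because the 3-acyloxy-4,5-dibromopyranone is an activated ester and would pass a small acyl group on to the primary alcohol. The forward step must tell the enolic from the primary hydroxyl.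

5 ⇒ 4. The two C–Br bonds at pyranone C4 and C5 (arene C3 and C2) are cut. These are the only ring CH positions and both are nucleophilic, so the halogens go on where no regiochemical choice exists. The demand is double bromination without oxidation of the enol lactone or the alcohol.

4 ⇒ 3. The CH2OH group is traced back to COOH. The demand is reduction of an acid in the presence of a conjugated lactone.

3 ⇒ 1 (through 2). The pyranone is opened to a six-carbon hexaric acid, whose carbons and oxygens are already in the right places. The forward step is a threefold dehydration with lactonisation, which erases all four stereocentres of 1.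

## Other disconnections considered

Alternative 1: The cut goes through C3–C4 and C5–C6 of each ring, so that the two oxygen-bearing carbons come from a dienophile and C1, C2, C3, C6 and C7 from a 2-substituted butadiene.
- Forward step: bis(2-methylenebut-3-en-1-yl) ether A1 would be heated with two equivalents of 4,5-dichloro-1,3-dioxol-2-one A2. Buffered hydrolysis of the chlorinated carbonate adducts would unmask 1,2-diones, which enolise to bis(3,4-dihydroxybenzyl) ether A3.
- In its favour: the dienophile is symmetrical, so the ring-forming step poses no regiochemical question. On that point it is better than the chosen plan. It is a normal-demand, concerted cycloaddition with no gas extrusion to rely on, and the number of steps to A3 should be equal to or lower than the number to 14.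
- Against it here: A3 has no bromine. Four aromatic brominations at C2 and C3 would have to be done on a free catechol, where C6 competes and the acid released threatens the 4-hydroxybenzyl ether. A1 is prone to polymerisation, and the tetrasubstituted, electron-poor A2 would need forcing temperatures.
- Comparison: structurally the chosen plan delivers all five substituents of each ring in the ring-forming event, and this alternative delivers three. Mechanistically the alternative is the more certain cycloaddition. In step economy it is shorter up to the key step, but it leaves the hardest problem, the halogen pattern, for the end.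

Alternative 2: The cut goes through C1–C2 and C2–C3, so C2 comes from a one-carbon nucleophile that takes the place of a ring oxygen.
- Forward step: the anion of nitromethane A5, made with a tert-butoxide base, would add to each 4-pyranone of bis[(5-allyloxy-4-oxo-4H-pyran-2-yl)methyl] ether A4. Ring opening and intramolecular nitro-aldol condensation would reclose each ring as a 4-nitrophenol, giving bis(4-allyloxy-5-hydroxy-2-nitrobenzyl) ether A6.
- In its favour: A4 is a robust pyranone ether that can be assembled by an ordinary base-mediated etherification. That is easier and safer than the preparation of 9, and on precursor access this alternative is the better one. The nitro group marks C2 for a later bromine.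
- Against it here: only C2 receives a handle. After A6 the C5 hydroxyl would need protection, both nitro groups would need reduction and a twofold diazotisation with Sandmeyer bromination, C3 would still need an electrophilic bromination in competition with C6, and the allyl groups would have to be removed. The nitronate could also add at either α-carbon of the pyranone.
- Comparison: structurally this alternative fixes one bromine position by construction, where the chosen plan fixes both. Mechanistically it is a stepwise polar addition, ring opening and ring closure. Its footing is about equal to that of the chosen cycloaddition, since each extends a known ring transformation to a new substitution pattern. In step economy it is better before the key step and clearly worse after it (five or more steps against one).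

Alternative 3: The cut removes both C1–C7 bonds, so the rings are bought as a finished arene and the bridge comes from a CH2–O–CH2 dielectrophile.
- Forward step: iodine–magnesium exchange on 2,3-dibromo-4,5-bis(tert-butyldimethylsilyloxy)-1-iodobenzene A7 would give the aryl Grignard reagent. Two equivalents of it would displace both chlorides of bis(chloromethyl) ether A8 to give bis[2,3-dibromo-4,5-bis(tert-butyldimethylsilyloxy)benzyl] ether A9.
- In its favour: it is the most convergent plan. The bond-forming step is a simple polar substitution whose outcome is easier to predict than a cycloaddition cascade, so on mechanism it is better than the chosen plan. A9 should need only one desilylation, so the step count is probably lower as well.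
- Against it here: A8 is a volatile, potent human carcinogen, which conflicts with the demand for a safe route. The arylmagnesium derived from A7 has an ortho bromine and can eliminate to an aryne unless kept cold. The whole regiochemical burden (iodine, two bromines and two oxygens in sequence) is moved into the synthesis of A7 by classical aromatic substitution.
- Comparison: structurally no ring is built and the substitution pattern must be solved separately. In step economy and predictability it is the equal or the better of the chosen plan. It loses on safety and on where the regiochemical problem ends up.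

Key step: step 8

Check of structures: pyranone C6, C5, C4 and C3 of 9 become arene C1, C2, C3 and C4 of 14, and the acetal carbons of 11 become C5 and C6. 1 is the meso (2R,3S,4R,5S) hexaric acid. The structures are consistent and no correction was needed. The pivalate is kept in 9 on purpose, as the hindered acyl group that resists acyl transfer.

Assumption: the enolic C3–OH of 5 is far more acidic than its primary alcohol, so one equivalent of amine base directs a single acylation to the enol oxygen.

## Route

Step 1
Reactants: 1 galactaric acid (mucic acid, meso, 2R,3S,4R,5S)
Product: 3 3-hydroxy-2-oxo-2H-pyran-6-carboxylic acid, via potassium 3-acetoxy-2-oxo-2H-pyran-6-carboxylate 2 (not isolated)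
Conditions: Ac2O, KOAc, 100 °C; then 3 M HCl, 60 °C
Reagents that add atoms: none
Why: Dehydrative lactonisation of an aldaric acid: in hot acetic anhydride with acetate base the acid is acetylated, closes to the δ-lactone and loses two acetates by β-elimination to give 2, whose enol acetate is then hydrolysed by aqueous acid; all four stereocentres of 1 are destroyed.

Step 2
Reactants: 3 3-hydroxy-2-oxo-2H-pyran-6-carboxylic acid
Product: 4 3-hydroxy-6-(hydroxymethyl)-2H-pyran-2-one
Conditions: BH3·THF (3.5 equiv), THF, 0 °C → rt; CH3OH quench
Reagents that add atoms: none
Why: Borane reduction of a carboxylic acid: the acyloxyborane of the free acid is reduced much faster than the conjugated enol lactone, and the electron-poor diene is a poor substrate for hydroboration at this temperature; the enolic OH only ties up hydride as a borate that methanol cleaves.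

Step 3
Reactants: 4 3-hydroxy-6-(hydroxymethyl)-2H-pyran-2-one
Product: 5 4,5-dibromo-3-hydroxy-6-(hydroxymethyl)-2H-pyran-2-one
Conditions: Br2 (2.2 equiv), NaOAc, AcOH, rt → 40 °C
Reagents that add atoms: bromine, BrBr
Why: Electrophilic bromination of a hydroxypyranone: C4 is the β-carbon of the C3 enol and C5 the β-carbon of the ring enol ester O1–C6=C5, and these are the only two ring CH positions; acetate takes up HBr so that the primary alcohol is not converted into a bromide.

Step 4
Reactants: 5 4,5-dibromo-3-hydroxy-6-(hydroxymethyl)-2H-pyran-2-one; 6 pivaloyl chloride
Product: 7 4,5-dibromo-6-(hydroxymethyl)-2-oxo-2H-pyran-3-yl pivalate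
Conditions: Et3N (1.05 equiv), CH2Cl2, −40 → 0 °C
Reagents that add atoms: none
Why: Chemoselective O-acylation: the enolic OH, acidified by the lactone carbonyl and the C4 bromine, is deprotonated by one equivalent of amine, and its oxyanion takes the hindered acid chloride well before the neutral primary alcohol reacts without an acyl-transfer catalyst.

Step 5
Reactants: 7 4,5-dibromo-6-(hydroxymethyl)-2-oxo-2H-pyran-3-yl pivalate
Product: 8 4,5-dibromo-6-(bromomethyl)-2-oxo-2H-pyran-3-yl pivalate
Conditions: CBr4, PPh3 (pre-mixed), CH2Cl2, 0 °C
Reagents that add atoms: carbon tetrabromide, BrC(Br)(Br)Br
Why: Appel reaction: bromide displaces the alkoxyphosphonium at an unhindered primary carbon under neutral conditions that leave the enol pivalate, the lactone and the ring bromides untouched; pre-forming the phosphonium reagent keeps free phosphine away from the electrophilic pyranone.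

Step 6
Reactants: 7 4,5-dibromo-6-(hydroxymethyl)-2-oxo-2H-pyran-3-yl pivalate; 8 4,5-dibromo-6-(bromomethyl)-2-oxo-2H-pyran-3-yl pivalate
Product: 9 bis[(4,5-dibromo-2-oxo-3-pivaloyloxy-2H-pyran-6-yl)methyl] ether
Conditions: Ag2O, 4 Å MS, CH2Cl2, dark, rt → 40 °C
Reagents that add atoms: none
Why: Silver-oxide-mediated Williamson etherification: Ag2O assists departure of the allylic-type primary bromide and takes up HBr, so the C–O bond forms without alkoxide or strong base that would cleave the enol ester or open the lactone; sieves keep water from hydrolysing 8.

Step 7
Reactants: 10 trimethylsilyl acetate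
Product: 11 1,1-bis(trimethylsilyloxy)ethene
Conditions: LiN(iPr)2, THF, −78 °C; Me3SiCl, −78 °C → rt; distillation
Reagents that add atoms: chlorotrimethylsilane, C[Si](C)(C)Cl
Why: Enolisation of a silyl ester and O-silylation of its lithium enolate, the standard preparation of bis-silyl ketene acetals; low temperature in THF favours O- over C-silylation, and the product is distilled and used fresh.

Step 8
Reactants: 9 bis[(4,5-dibromo-2-oxo-3-pivaloyloxy-2H-pyran-6-yl)methyl] ether; 11 1,1-bis(trimethylsilyloxy)ethene
Product: 14 bis(2,3-dibromo-4-pivaloyloxy-5-trimethylsilyloxybenzyl) ether, via twofold bridged lactone cycloadduct 12 (not isolated), via twofold cyclohexadiene silyl acetal 13 (not isolated)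
Conditions: 11 (6 equiv), PhMe, 60 → 110 °C, sealed tube, Ar; volatiles removed in vacuo, crude used directly
Reagents that add atoms: none
Why: The nucleophilic CH2 end of 11 bonds to pyranone C6, the ring-oxygen-bearing and most electrophilic diene terminus, and the acetal carbon bonds to C3 next to the lactone carbonyl, in an inverse-electron-demand [4+2] cycloaddition that may be concerted and asynchronous or a Michael addition followed by closure, giving bridged lactone 12 on both halves. 12 loses CO2 irreversibly by retro-[4+2] to cyclohexadiene 13, and 1,2-elimination of Me3SiOH across the acetal carbon and its CH2 neighbour aromatises each ring. The closest known reaction type is the benzannulation of electron-poor 2-pyranones with ketene dialkyl acetals (cycloaddition, decarboxylation, loss of alcohol), together with the cycloadditions of bromo-2-pyranones with enol ethers, which take the same orientation. Each benzene ring is closed by cycloaddition, the bonds C6–C1 and C4–C5 (arene numbering) being made in one event, once on each half of 9. No stereocentre is created in 14; the bridgeheads of 12 are transient and their configuration does not matter. The selectivity needed is regiochemical, and the polarisation of the dienyl lactone secures it: C6 is the δ-acceptor carbon conjugated to the carbonyl, and the incipient oxocarbenium carbon of the acetal can only collapse onto C3, so the new oxygen arrives at arene C5 and the hydrogen at C6. The two bromines and the acyloxy group lower the diene LUMO, and 11 is among the most nucleophilic two-carbon alkenes, so the reaction should proceed although every diene carbon is substituted. If part of the acetal loses a silyl group instead and gives the free C5 phenol, the result after step 9 is the same.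

Step 9
Reactants: 14 bis(2,3-dibromo-4-pivaloyloxy-5-trimethylsilyloxybenzyl) ether
Product: 15 bis(2,3-dibromo-4,5-dihydroxybenzyl) ether
Conditions: K2CO3, degassed CH3OH, 0 °C → rt, Ar; then cold 1 M HCl to pH 4
Reagents that add atoms: none
Why: Base-mediated methanolysis: methoxide cleaves the aryl silyl ethers at once and then the aryl pivalates, whose leaving group is a stabilised dibromophenoxide (the freed neighbouring phenoxide can relay the acyl group); cold, oxygen-free conditions and a mild acidic quench should keep the catecholates from oxidising and the 4-hydroxybenzyl ether from ionising.

## Compound list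

1 | galactaric acid (mucic acid, meso, 2R,3S,4R,5S) | OC(=O)[C@H](O)[C@@H](O)[C@@H](O)[C@H](O)C(=O)O | starting material
2 | potassium 3-acetoxy-2-oxo-2H-pyran-6-carboxylate | CC(=O)OC1=CC=C(C(=O)[O-])OC1=O.[K+] | intermediate (not isolated)
3 | 3-hydroxy-2-oxo-2H-pyran-6-carboxylic acid | OC(=O)C1=CC=C(O)C(=O)O1 | intermediate
4 | 3-hydroxy-6-(hydroxymethyl)-2H-pyran-2-one | OCC1=CC=C(O)C(=O)O1 | intermediate
5 | 4,5-dibromo-3-hydroxy-6-(hydroxymethyl)-2H-pyran-2-one | OCC1=C(Br)C(Br)=C(O)C(=O)O1 | intermediate
6 | pivaloyl chloride | CC(C)(C)C(Cl)=O | starting material
7 | 4,5-dibromo-6-(hydroxymethyl)-2-oxo-2H-pyran-3-yl pivalate | CC(C)(C)C(=O)OC1=C(Br)C(Br)=C(CO)OC1=O | intermediate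
8 | 4,5-dibromo-6-(bromomethyl)-2-oxo-2H-pyran-3-yl pivalate | CC(C)(C)C(=O)OC1=C(Br)C(Br)=C(CBr)OC1=O | intermediate
9 | bis[(4,5-dibromo-2-oxo-3-pivaloyloxy-2H-pyran-6-yl)methyl] ether | CC(C)(C)C(=O)OC1=C(Br)C(Br)=C(COCC2=C(Br)C(Br)=C(OC(=O)C(C)(C)C)C(=O)O2)OC1=O | intermediate
10 | trimethylsilyl acetate | CC(=O)O[Si](C)(C)C | starting material
11 | 1,1-bis(trimethylsilyloxy)ethene | C=C(O[Si](C)(C)C)O[Si](C)(C)C | intermediate
12 | bis{[5,6-dibromo-3-oxo-4-pivaloyloxy-8,8-bis(trimethylsilyloxy)-2-oxabicyclo[2.2.2]oct-5-en-1-yl]methyl} ether (mixture of bridgehead stereoisomers, transient) | O(CC12OC(=O)C(OC(=O)C(C)(C)C)(C(Br)=C1Br)C(O[Si](C)(C)C)(O[Si](C)(C)C)C2)CC12OC(=O)C(OC(=O)C(C)(C)C)(C(Br)=C1Br)C(O[Si](C)(C)C)(O[Si](C)(C)C)C2 | intermediate (not isolated)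
13 | bis{[2,3-dibromo-4-pivaloyloxy-5,5-bis(trimethylsilyloxy)cyclohexa-1,3-dien-1-yl]methyl} ether | O(CC1=C(Br)C(Br)=C(OC(=O)C(C)(C)C)C(O[Si](C)(C)C)(O[Si](C)(C)C)C1)CC1=C(Br)C(Br)=C(OC(=O)C(C)(C)C)C(O[Si](C)(C)C)(O[Si](C)(C)C)C1 | intermediate (not isolated)
14 | bis(2,3-dibromo-4-pivaloyloxy-5-trimethylsilyloxybenzyl) ether | CC(C)(C)C(=O)Oc1c(O[Si](C)(C)C)cc(COCc2cc(O[Si](C)(C)C)c(OC(=O)C(C)(C)C)c(Br)c2Br)c(Br)c1Br | intermediate
15 | bis(2,3-dibromo-4,5-dihydroxybenzyl) ether | Oc1cc(COCc2cc(O)c(O)c(Br)c2Br)c(Br)c(Br)c1O | target

## Step count and least certain steps

Total step count: 9. Longest linear sequence: 8 steps (steps 1 to 6, then 8 and 9); step 7 is a one-step side branch.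

Step 8 (key step). The most likely failure is silyl transfer inside a zwitterionic Michael adduct: the silyl group of the oxocarbenium end migrates to the pyranone dienolate oxygen, and the reaction is diverted to open-chain conjugate addition instead of ring closure. A second possible failure is loss of 11 by O-to-C silyl migration or hydrolysis before it engages the fully substituted diene. The fallback sets out from 9 and returns at 15; it uses a silicon-free ketene dialkyl acetal with acid-labile alkyl groups. Bromoacetaldehyde diethyl acetal would be exchanged with 4-methoxybenzyl alcohol (catalytic pyridinium p-toluenesulfonate, ethanol distilled off) to give 2-bromo-1,1-bis(4-methoxybenzyloxy)ethane F1. KOC(CH3)3 would dehydrobrominate it to 1,1-bis(4-methoxybenzyloxy)ethene F2. Heating 9 with F2 in toluene should give, by the same cycloaddition, loss of CO2 and loss of 4-methoxybenzyl alcohol, bis[2,3-dibromo-5-(4-methoxybenzyloxy)-4-pivaloyloxybenzyl] ether F3. Trifluoroacetic acid with anisole at 0 °C should remove the 4-methoxybenzyl groups while the pivalates keep the central ether electron-poor, giving bis(2,3-dibromo-5-hydroxy-4-pivaloyloxybenzyl) ether F4. The methanolysis of step 9 would then convert F4 into 15.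

Step 3. The most likely failure is stalling after the first bromination, because the second substitution at C5 must take place on a ring deactivated by the first halogen; forcing it invites oxidative degradation of the enol lactone. The fallback sets out from 4 and returns at 7; it separates the two halogenations by mechanism. One equivalent of N-bromosuccinimide (CH3CN, 0 °C) would substitute only the enol position to give 4-bromo-3-hydroxy-6-(hydroxymethyl)-2H-pyran-2-one F5. Acylation with 6 as in step 4 would give 4-bromo-6-(hydroxymethyl)-2-oxo-2H-pyran-3-yl pivalate F6. Bromine would then be added across the C5=C6 enol-ester double bond (CH2Cl2, −20 °C) to give 4,5,6-tribromo-6-(hydroxymethyl)-2-oxo-5,6-dihydro-2H-pyran-3-yl pivalate F7. Triethylamine would eliminate HBr (H5 and the C6 bromide) and restore the pyranone as 7.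

Step 6. The most likely failure is slow substitution, because the alcohol is a weak nucleophile and the bromide, next to an electron-poor ring, ionises poorly; hydrolysis of 8 and intermolecular acyl transfer would then compete. The fallback sets out from 7 and returns at 9; it is a reductive etherification. Dess–Martin periodinane would oxidise part of 7 to 4,5-dibromo-6-formyl-2-oxo-2H-pyran-3-yl pivalate F8. F8, 7, triethylsilane and catalytic trimethylsilyl triflate (CH2Cl2, −40 → 0 °C) would be joined through the oxocarbenium ion and hydride transfer to give 9.

Step 9. The most likely failure is expulsion of the benzylic alkoxide by the C4 phenoxide (quinone methide formation) followed by addition of methanol, which would cut the central ether; air oxidation of the catecholate is the second risk. The fallback sets out from 14 and returns at 15; it makes no new compound (entry F0). It is a reductive deacylation without alcohol solvent: iBu2AlH (CH2Cl2, −78 °C) would reduce both pivalates to aluminium phenoxides and 2,2-dimethylpropan-1-ol, and work-up with aqueous potassium sodium tartrate and dilute acid would hydrolyse the silyl ethers.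

## Further compounds

F1 | step 8 | 2-bromo-1,1-bis(4-methoxybenzyloxy)ethane | BrCC(OCc1ccc(OC)cc1)OCc1ccc(OC)cc1
F2 | step 8 | 1,1-bis(4-methoxybenzyloxy)ethene | C=C(OCc1ccc(OC)cc1)OCc1ccc(OC)cc1
F3 | step 8 | bis[2,3-dibromo-5-(4-methoxybenzyloxy)-4-pivaloyloxybenzyl] ether | CC(C)(C)C(=O)Oc1c(OCc2ccc(OC)cc2)cc(COCc2cc(OCc3ccc(OC)cc3)c(OC(=O)C(C)(C)C)c(Br)c2Br)c(Br)c1Br
F4 | step 8 | bis(2,3-dibromo-5-hydroxy-4-pivaloyloxybenzyl) ether | CC(C)(C)C(=O)Oc1c(O)cc(COCc2cc(O)c(OC(=O)C(C)(C)C)c(Br)c2Br)c(Br)c1Br
F5 | step 3 | 4-bromo-3-hydroxy-6-(hydroxymethyl)-2H-pyran-2-one | OCC1=CC(Br)=C(O)C(=O)O1
F6 | step 3 | 4-bromo-6-(hydroxymethyl)-2-oxo-2H-pyran-3-yl pivalate | CC(C)(C)C(=O)OC1=C(Br)C=C(CO)OC1=O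
F7 | step 3 | 4,5,6-tribromo-6-(hydroxymethyl)-2-oxo-5,6-dihydro-2H-pyran-3-yl pivalate (racemic mixture of diastereomers) | CC(C)(C)C(=O)OC1=C(Br)C(Br)C(Br)(CO)OC1=O
F8 | step 6 | 4,5-dibromo-6-formyl-2-oxo-2H-pyran-3-yl pivalate | CC(C)(C)C(=O)OC1=C(Br)C(Br)=C(C=O)OC1=O
F0 | step 9 | none | none
A1 | alternative 1 | bis(2-methylenebut-3-en-1-yl) ether | C=CC(=C)COCC(=C)C=C
A2 | alternative 1 | 4,5-dichloro-1,3-dioxol-2-one | O=C1OC(Cl)=C(Cl)O1
A3 | alternative 1 | bis(3,4-dihydroxybenzyl) ether | Oc1ccc(COCc2ccc(O)c(O)c2)cc1O
A4 | alternative 2 | bis[(5-allyloxy-4-oxo-4H-pyran-2-yl)methyl] ether | C=CCOC1=COC(COCC2=CC(=O)C(OCC=C)=CO2)=CC1=O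
A5 | alternative 2 | nitromethane | C[N+](=O)[O-]
A6 | alternative 2 | bis(4-allyloxy-5-hydroxy-2-nitrobenzyl) ether | C=CCOc1cc([N+](=O)[O-])c(COCc2cc(O)c(OCC=C)cc2[N+](=O)[O-])cc1O
A7 | alternative 3 | 2,3-dibromo-4,5-bis(tert-butyldimethylsilyloxy)-1-iodobenzene | CC(C)(C)[Si](C)(C)Oc1cc(I)c(Br)c(Br)c1O[Si](C)(C)C(C)(C)C
A8 | alternative 3 | bis(chloromethyl) ether | ClCOCCl
A9 | alternative 3 | bis[2,3-dibromo-4,5-bis(tert-butyldimethylsilyloxy)benzyl] ether | CC(C)(C)[Si](C)(C)Oc1cc(COCc2cc(O[Si](C)(C)C(C)(C)C)c(O[Si](C)(C)C(C)(C)C)c(Br)c2Br)c(Br)c(Br)c1O[Si](C)(C)C(C)(C)C
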